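The product Xp levels off in these flasks well short of what the charge seems to allow, and a new recipe can't be judged until that is understood.

| flask | Xa | Xb | time |
|---|---|---|---|
| south | 0.400 M | 0.600 M |  |
| north-east | 0.200 M | 0.400 M |  |
| south-west | 0.800 M | 0.600 M |  |
| south-east | 0.400 M | 0.900 M |  |
| north-west | 0.800 M | 0.200 M | 16 h |

- south run (time / h: [Xp] / M): 2.3: 0.013; 4.6: 0.052; 6.9: 0.059; 9.1: 0.085; 11: 0.085; 14: 0.093; 16: 0.092
- north-east run (time / h: [Xp] / M): 2.3: 0.003; 4.6: 0.012; 6.9: 0.003; 9.1: 0.009; 11: 0; 14: 0.022; 16: 0.011
- south-west run (time / h: [Xp] / M): 2.3: 0.125; 4.6: 0.238; 6.9: 0.261; 9.1: 0.267; 11: 0.261; 14: 0.277; 16: 0.270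
- south-east run (time / h: [Xp] / M): 2.3: 0.035; 4.6: 0.086; 6.9: 0.097; 9.1: 0.138; 11: 0.124; 14: 0.117; 16: 0.133

(scatter of a reading: 0.006 M)

* order of the initial rate in [Xb], near the charge of the south run, the rate being that where two percent of its Xa are Xp
* order of the initial rate in [Xa], near the charge of the south run, the rate being that where two percent of its Xa are Xp (one fixed amount of Xp, the same in the runs compared)
* Xp in the north-west run at 16 h, as a share of the Xa charged

- Overall: Xa + Xb -> Xp.
- Constant volume, constant temperature.
- An order is taken over about fifteen percent of the charge, up and down.

We take the mean of the readings from 11 h on as each run's level. The south run levels at 0.0900 M, which is 22.5% of its Xa, so 77.5% of the cXa charged is not in Xp. A flask that halts with so much Xa unaccounted for should not care about more Xa. Yet the south-west run, with twice the cXa and the same cXb, levels at 0.269 M, which is 2.99 times as much.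

A level need not mean that the charge has ended. Suppose something stops the making at a pace that does not follow the charge. Dividing the rate of making by the pace of stopping removes time, and the level then goes with the rate of making. We try the square of cXa times cXb, and call the level divided by this product the plateau number. It comes to 0.938 /M² in the south run, 0.866 /M² in the south-east run, 0.687 /M² in the north-east run and 0.701 /M² in the south-west run, though the product itself spans a factor of 24.0. The north-east level is 0.0110 M against a scatter of 0.006 M per reading, so its number is rough.

In the north-west run Xb is the limiting reagent, at 0.200 M against 0.800 M of Xa. The south-west run has the same cXa, and among the south, south-east and south-west runs it has matched the largest share of its Xb by Xp, 44.9%. So we carry its plateau number, the level over the square of cXa times cXb, and get 0.0898 M, or 11.2% of the Xa charged.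

The forecast gives orders of 0.9 in cXb and 2.1 in cXa, and for the north-west run 13% of the Xa charged, which is higher than our share. It reads the levels as “a dying catalyst or similar”.

The flask gives orders of 0.91 in cXb and 1.5 in cXa, the second lower than the forecast's, and for the north-west run 11.5% of the Xa charged, so the north-west plateau number is 0.717 /M², near the south-west reading.

    Xa → Xi (0.1696 /h)
    Xi + Xb → Xp (0.1242 /M/h)
    Xi → Xq (0.3481 /h)
    2 Xb → Z (0.4572 /M/h)
    Xa + Xb + Xp → 2 Xp (10.04 /M²/h)

In the north-west run Xb also passes into Z, which is not product. Take away the passing of 2 Xb into Z, and that run's share rises from 11.5% to 22.9%. Its plateau number then becomes 1.43 /M², twice the value with that loss in place.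

(Readings and results come from a simulation from invented constants.)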